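**Retrosynthetic overview**

1. Target 29 ⇐ desilylation of 28 ⇐ one-flask closure of the open-chain bromo enal 26: first the C6–C7 bond (ten-membered carbocycle, the bond the sesquiterpene cyclase makes between farnesyl C1 and C10), then the O6–C12 γ-lactone.
2. 26 ⇐ C7 aldehyde 21 + methyl propiolate (C11–C13 acrylate unit); the C6 enal comes from a primary silyl ether.
3. 21 ⇐ aldehyde 18 + (Z)-vinyl iodide 7 (C3–C4 bond, C3 stereocentre); the C9 ester comes from epoxy acid 3 (Sharpless epoxidation).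
4. 18 ⇐ Z-selective Wittig reaction (C10=C1) of the L-tartrate-derived methyl ketone 10 (C8 and C9 from the chiral pool) with a C1–C3 ylide.
5. No ring is formed before step 18; every stereocentre except C6 and C7 is already present in the open chain, which carries all three ester groups when it is cyclised.

Assumption: the SMILES is taken literally, i.e. a 6,12-cis-fused (1(10)Z,4Z)-germacranolide with a (2S,3R)-epoxy ester; labels C1–C15 follow germacranolide numbering (C6 lactone carbinol, C7 ring fusion, C8 carbinol, C9 acyloxy carbon, C10(C14)=C1, C2 methylene, C3 acetoxy carbon, C4(C15)=C5, C11=C13, C12 carbonyl).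

**Route**

Step 1
Reactants: 1 (E)-2-methylbut-2-en-1-ol
Product: 2 [(2R,3R)-2,3-dimethyloxiran-2-yl]methanol
Conditions: Ti(OiPr)4 (10 mol %), D-(−)-diethyl tartrate (12 mol %), tBuOOH, 4 Å sieves, CH2Cl2, −20 °C
Reagents that add atoms: tert-butyl hydroperoxide, CC(C)(C)OO
Why: Sharpless asymmetric epoxidation; with D-(−)-diethyl tartrate the oxygen is delivered to the face that gives the (2R,3R)-epoxy alcohol, and the E alkene fixes the two methyl groups cis.

Step 2
Reactants: 2 [(2R,3R)-2,3-dimethyloxiran-2-yl]methanol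
Product: 3 (2S,3R)-2,3-dimethyloxirane-2-carboxylic acid
Conditions: RuCl3 (2 mol %), NaIO4 (3 equiv), MeCN/EtOAc/H2O, 0 °C → rt
Reagents that add atoms: water, O
Why: RuO4-catalysed oxidation of the primary alcohol to the acid through the aldehyde hydrate leaves the epoxide and both stereocentres untouched (C2 becomes S only through the priority change).

Step 3
Reactants: 4 but-2-yn-1-ol
Product: 6 (Z)-3-iodobut-2-en-1-ol, via alkenylaluminate 5 (not isolated)
Conditions: NaAlH2(OCH2CH2OCH3)2, THF, 0 °C → rt; then I2, −78 °C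
Reagents that add atoms: iodine, II
Why: Hydroxyl-directed trans-hydroalumination of the propargylic alcohol and iodinolysis with retention place iodine cis to CH2OH, which fixes the Z geometry of the later C4=C5 bond.

Step 4
Reactants: 6 (Z)-3-iodobut-2-en-1-ol
Product: 7 triethyl{[(2Z)-3-iodobut-2-en-1-yl]oxy}silane
Conditions: Et3SiCl, imidazole, CH2Cl2, 0 °C
Reagents that add atoms: chlorotriethylsilane, CC[Si](Cl)(CC)CC
Why: Standard silylation; a primary triethylsilyl ether is chosen because step 17 oxidises it directly to the aldehyde.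

Step 5
Reactants: 8 dimethyl (4R,5R)-2,2-dimethyl-1,3-dioxolane-4,5-dicarboxylate
Product: 9 (4R,5R)-N,N,N',N',2,2-hexamethyl-1,3-dioxolane-4,5-dicarboxamide
Conditions: Me2NH (excess), MeOH, rt
Reagents that add atoms: dimethylamine, CNC
Why: Aminolysis of the activated α-alkoxy esters; the trans-acetonide holds both stereocentres (later C8 and C9).

Step 6
Reactants: 9 (4R,5R)-N,N,N',N',2,2-hexamethyl-1,3-dioxolane-4,5-dicarboxamide
Product: 10 (4R,5R)-5-acetyl-N,N,2,2-tetramethyl-1,3-dioxolane-4-carboxamide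
Conditions: MeMgBr (1.5 equiv), THF, −10 °C; aq. NH4Cl
Reagents that add atoms: methylmagnesium bromide, C[Mg]Br
Why: Mono-addition of a Grignard reagent to a tartaric bis(dimethylamide) (Prasad desymmetrisation); the chelated tetrahedral adduct blocks over-addition and attack at the second amide, so the two carboxyl ends become C10 (ketone) and C7 (amide).

Step 7
Reactants: 10 (4R,5R)-5-acetyl-N,N,2,2-tetramethyl-1,3-dioxolane-4-carboxamide; 11 [2-(1,3-dioxolan-2-yl)ethyl]triphenylphosphonium bromide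
Product: 13 (4R,5S)-5-[(2Z)-4-(1,3-dioxolan-2-yl)but-2-en-2-yl]-N,N,2,2-tetramethyl-1,3-dioxolane-4-carboxamide, via ylide 12 (not isolated)
Conditions: KN(SiMe3)2, THF, −78 °C; then 10, −78 °C → rt
Reagents that add atoms: none
Why: Wittig olefination of an α-alkoxy methyl ketone with a non-stabilised ylide is Z-selective for the trisubstituted allylic ether (Still), which sets the C1=C10 geometry with C9 cis to C2.

Step 8
Reactants: 13 (4R,5S)-5-[(2Z)-4-(1,3-dioxolan-2-yl)but-2-en-2-yl]-N,N,2,2-tetramethyl-1,3-dioxolane-4-carboxamide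
Product: 14 (2R,3S,4Z)-6-(1,3-dioxolan-2-yl)-2,3-dihydroxy-N,N,4-trimethylhex-4-enamide
Conditions: HOCH2CH2OH (20 equiv), TsOH·H2O (10 mol %), THF, 40 °C
Reagents that add atoms: none
Why: Acid-catalysed transketalisation; excess ethylene glycol takes over the acetone unit, while the aldehyde dioxolane is already the glycol acetal and stays intact.

Step 9
Reactants: 14 (2R,3S,4Z)-6-(1,3-dioxolan-2-yl)-2,3-dihydroxy-N,N,4-trimethylhex-4-enamide
Product: 15 (2R,3S,4Z)-2-[(tert-butyldimethylsilyl)oxy]-6-(1,3-dioxolan-2-yl)-3-hydroxy-N,N,4-trimethylhex-4-enamide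
Conditions: tBuMe2SiCl (1.05 equiv), imidazole, DMF, −20 → 0 °C
Reagents that add atoms: tert-butyldimethylsilyl chloride, CC(C)(C)[Si](C)(C)Cl
Why: Regioselective silylation; the hydroxyl α to the amide (C8–OH) is the more acidic one and is expected to react first, leaving the allylic C9–OH free.

Step 10
Reactants: 15 (2R,3S,4Z)-2-[(tert-butyldimethylsilyl)oxy]-6-(1,3-dioxolan-2-yl)-3-hydroxy-N,N,4-trimethylhex-4-enamide; 3 (2S,3R)-2,3-dimethyloxirane-2-carboxylic acid
Product: 17 C9 epoxy ester of 15, via mixed anhydride 16 (not isolated)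
Conditions: 3, 2,4,6-trichlorobenzoyl chloride, Et3N, toluene, rt; then 15, DMAP, rt → 40 °C
Reagents that add atoms: none
Why: Yamaguchi esterification through the mixed anhydride acylates the hindered allylic C9–OH; the α,α-disubstituted epoxy acid has no α-hydrogen, so neither epoxide stereocentre can epimerise.

Step 11
Reactants: 17 C9 epoxy ester of 15
Product: 18 C3 aldehyde (β,γ-unsaturated; amide at C7)
Conditions: PPTS (0.3 equiv), acetone/H2O 10:1, 50 °C
Reagents that add atoms: water, O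
Why: Mild acetal hydrolysis releases the β,γ-unsaturated aldehyde without moving the double bond and without cleaving the secondary silyl ether or the electron-poor epoxide.

Step 12
Reactants: 18 C3 aldehyde (β,γ-unsaturated; amide at C7); 7 triethyl{[(2Z)-3-iodobut-2-en-1-yl]oxy}silane
Product: 19 C3 allylic alcohol (3S; C6–OSiEt3)
Conditions: CrCl2 (4 equiv), NiCl2 (2 mol %), Kishi-type chiral sulfonamide–oxazoline ligand (antipode chosen for re-face addition), Et3N, THF, rt
Reagents that add atoms: none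
Why: Nozaki–Hiyama–Kishi alkenylation is chemoselective for the aldehyde beside amide, esters and epoxide; the chiral ligand on chromium directs the alkenyl group to the re face of the aldehyde and so sets C3 (S), and the iodide's Z geometry is retained.

Step 13
Reactants: 19 C3 allylic alcohol (3S; C6–OSiEt3)
Product: 20 C3 acetate
Conditions: Ac2O, pyridine, DMAP (cat.), CH2Cl2, 0 °C → rt
Reagents that add atoms: acetic anhydride, CC(=O)OC(C)=O
Why: Acetylation of the only free hydroxyl installs the C3 acetate of the target with retention.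

Step 14
Reactants: 20 C3 acetate
Product: 21 C7 aldehyde
Conditions: Cp2Zr(H)Cl (1.8 equiv), THF, rt, 20 min; wet silica
Reagents that add atoms: none
Why: Cp2Zr(H)Cl reduces a tertiary amide to the aldehyde through a stable zirconated hemiaminal and leaves esters, epoxide and silyl ethers alone (Georg reduction); the neutral conditions do not enolise C8.

Step 15
Reactants: 21 C7 aldehyde; 22 methyl prop-2-ynoate
Product: 24 Baylis–Hillman-type allylic alcohol (C7 epimers), via vinylalane 23 (not isolated)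
Conditions: 22, iBu2AlH, N-methylmorpholine N-oxide, THF, 0 °C; then 21, 0 °C → rt
Reagents that add atoms: none
Why: Vinylalumination (conjugate hydroalumination of the ynoate, then 1,2-addition of the α-aluminoacrylate) gives the Baylis–Hillman-type adduct without an amine base that could epimerise C8 or eliminate the C9 ester; the new carbinol centre is erased in step 16.

Step 16
Reactants: 24 Baylis–Hillman-type allylic alcohol (C7 epimers)
Product: 25 (Z)-allylic bromide (C13–Br; C7=C11)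
Conditions: N-bromosuccinimide, Me2S, CH2Cl2, −20 → 0 °C
Reagents that add atoms: N-bromosuccinimide, O=C1CCC(=O)N1Br
Why: Corey–Kim-type activation of the Baylis–Hillman alcohol and SN2' attack of bromide give the thermodynamically preferred (Z)-2-(bromomethyl)enoate, which makes C7 sp2 and C13 the allylic halide.

Step 17
Reactants: 25 (Z)-allylic bromide (C13–Br; C7=C11)
Product: 26 open-chain bromo enal (C6 aldehyde)
Conditions: (COCl)2, DMSO, CH2Cl2, −78 °C; 25, −78 → −40 °C; iPr2NEt, −78 → −20 °C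
Reagents that add atoms: none
Why: Swern conditions oxidise a primary triethylsilyl ether directly to the aldehyde while the secondary tert-butyldimethylsilyl ether survives; the hindered amine at low temperature spares the allylic bromide and the Z-enal.

Step 18
Reactants: 26 open-chain bromo enal (C6 aldehyde)
Product: 28 8-O-silyl germacranolide, via hydroxy ester 27 (not isolated)
Conditions: CrCl2 (10 equiv), THF, 25 °C, 26 added over 12 h to 2 mM; aq. NH4Cl
Reagents that add atoms: none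
Why: Intramolecular Nozaki–Hiyama allylation (Barbier-type 2-(alkoxycarbonyl)allylation) then lactonisation: the allylchromium attacks the enal through C7, closing the ten-membered ring at the C6–C7 bond that the sesquiterpene cyclase makes, and the C6 alkoxide then closes the γ-lactone onto C12; the allylmetal keeps C8 cis to CH2Cr, so the chair transition state gives the 6,7-syn adduct (cis-lactone, 6S), and allylic 1,3-strain holds H8 in the alkene plane so that the aldehyde should add anti to the C9 branch (Houk model for allylic ethers), giving the C7 configuration of the target.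

Step 19
Reactants: 28 8-O-silyl germacranolide
Product: 29 CNP0137407.7 (target)
Conditions: HF·pyridine, pyridine, THF, 0 °C → rt
Reagents that add atoms: none
Why: Buffered fluoride desilylation frees the C8 hydroxyl without the basic media that would cause acyl migration from O9 to O8 or relactonisation onto O8; the C7 label changes from S to R only through the priority change.

**Compound list**

1 | (E)-2-methylbut-2-en-1-ol | C/C=C(\C)CO | starting material
2 | [(2R,3R)-2,3-dimethyloxiran-2-yl]methanol | OC[C@@]1(C)O[C@@H]1C | intermediate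
3 | (2S,3R)-2,3-dimethyloxirane-2-carboxylic acid | OC(=O)[C@@]1(C)O[C@@H]1C | intermediate
4 | but-2-yn-1-ol | CC#CCO | starting material
5 | alkenylaluminate: sodium 2,2-bis(2-methoxyethoxy)-3-methyl-2,5-dihydro-1,2-oxaaluminol-2-uide | [Na+].CC1=CCO[Al-]1(OCCOC)OCCOC | intermediate
6 | (Z)-3-iodobut-2-en-1-ol | OC/C=C(/C)I | intermediate
7 | triethyl{[(2Z)-3-iodobut-2-en-1-yl]oxy}silane | CC[Si](CC)(CC)OC/C=C(/C)I | intermediate
8 | dimethyl (4R,5R)-2,2-dimethyl-1,3-dioxolane-4,5-dicarboxylate | COC(=O)[C@@H]1OC(C)(C)O[C@H]1C(=O)OC | starting material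
9 | (4R,5R)-N,N,N',N',2,2-hexamethyl-1,3-dioxolane-4,5-dicarboxamide | CN(C)C(=O)[C@@H]1OC(C)(C)O[C@H]1C(=O)N(C)C | intermediate
10 | (4R,5R)-5-acetyl-N,N,2,2-tetramethyl-1,3-dioxolane-4-carboxamide | CC(=O)[C@@H]1OC(C)(C)O[C@H]1C(=O)N(C)C | intermediate
11 | [2-(1,3-dioxolan-2-yl)ethyl]triphenylphosphonium bromide | [Br-].C1COC(CC[P+](c2ccccc2)(c2ccccc2)c2ccccc2)O1 | starting material
12 | ylide: 2-[2-(triphenyl-λ5-phosphanylidene)ethyl]-1,3-dioxolane | C1COC(CC=P(c2ccccc2)(c2ccccc2)c2ccccc2)O1 | intermediate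
13 | (4R,5S)-5-[(2Z)-4-(1,3-dioxolan-2-yl)but-2-en-2-yl]-N,N,2,2-tetramethyl-1,3-dioxolane-4-carboxamide | C1COC(O1)C/C=C(/C)[C@@H]2OC(C)(C)O[C@H]2C(=O)N(C)C | intermediate
14 | (2R,3S,4Z)-6-(1,3-dioxolan-2-yl)-2,3-dihydroxy-N,N,4-trimethylhex-4-enamide | C1COC(O1)C/C=C(/C)[C@H](O)[C@@H](O)C(=O)N(C)C | intermediate
15 | (2R,3S,4Z)-2-[(tert-butyldimethylsilyl)oxy]-6-(1,3-dioxolan-2-yl)-3-hydroxy-N,N,4-trimethylhex-4-enamide | C1COC(O1)C/C=C(/C)[C@H](O)[C@@H](O[Si](C)(C)C(C)(C)C)C(=O)N(C)C | intermediate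
16 | mixed anhydride: (2S,3R)-2,3-dimethyloxirane-2-carboxylic 2,4,6-trichlorobenzoic anhydride | O=C(OC(=O)[C@@]1(C)O[C@@H]1C)c2c(Cl)cc(Cl)cc2Cl | intermediate
17 | C9 epoxy ester of 15: (2R,3S,4Z)-2-[(tert-butyldimethylsilyl)oxy]-1-(dimethylamino)-6-(1,3-dioxolan-2-yl)-4-methyl-1-oxohex-4-en-3-yl (2S,3R)-2,3-dimethyloxirane-2-carboxylate | C1COC(O1)C/C=C(/C)[C@H](OC(=O)[C@@]2(C)O[C@@H]2C)[C@@H](O[Si](C)(C)C(C)(C)C)C(=O)N(C)C | intermediate
18 | C3 aldehyde: (2R,3S,4Z)-2-[(tert-butyldimethylsilyl)oxy]-1-(dimethylamino)-4-methyl-1,7-dioxohept-4-en-3-yl (2S,3R)-2,3-dimethyloxirane-2-carboxylate | O=CC/C=C(/C)[C@H](OC(=O)[C@@]1(C)O[C@@H]1C)[C@@H](O[Si](C)(C)C(C)(C)C)C(=O)N(C)C | intermediate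
19 | C3 allylic alcohol: (2R,3S,4Z,7S,8Z)-2-[(tert-butyldimethylsilyl)oxy]-1-(dimethylamino)-7-hydroxy-4,8-dimethyl-1-oxo-10-[(triethylsilyl)oxy]deca-4,8-dien-3-yl (2S,3R)-2,3-dimethyloxirane-2-carboxylate | CC[Si](CC)(CC)OC/C=C(/C)[C@@H](O)C/C=C(/C)[C@H](OC(=O)[C@@]1(C)O[C@@H]1C)[C@@H](O[Si](C)(C)C(C)(C)C)C(=O)N(C)C | intermediate
20 | C3 acetate: (2R,3S,4Z,7S,8Z)-7-acetoxy-2-[(tert-butyldimethylsilyl)oxy]-1-(dimethylamino)-4,8-dimethyl-1-oxo-10-[(triethylsilyl)oxy]deca-4,8-dien-3-yl (2S,3R)-2,3-dimethyloxirane-2-carboxylate | CC[Si](CC)(CC)OC/C=C(/C)[C@@H](OC(C)=O)C/C=C(/C)[C@H](OC(=O)[C@@]1(C)O[C@@H]1C)[C@@H](O[Si](C)(C)C(C)(C)C)C(=O)N(C)C | intermediate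
21 | C7 aldehyde: (2R,3S,4Z,7S,8Z)-7-acetoxy-2-[(tert-butyldimethylsilyl)oxy]-4,8-dimethyl-1-oxo-10-[(triethylsilyl)oxy]deca-4,8-dien-3-yl (2S,3R)-2,3-dimethyloxirane-2-carboxylate | CC[Si](CC)(CC)OC/C=C(/C)[C@@H](OC(C)=O)C/C=C(/C)[C@H](OC(=O)[C@@]1(C)O[C@@H]1C)[C@@H](O[Si](C)(C)C(C)(C)C)C=O | intermediate
22 | methyl prop-2-ynoate | C#CC(=O)OC | starting material
23 | vinylalane: methyl 2-[bis(2-methylpropyl)alumanyl]prop-2-enoate | C=C(C(=O)OC)[Al](CC(C)C)CC(C)C | intermediate
24 | Baylis–Hillman-type allylic alcohol: methyl (3RS,4S,5S,6Z,9S,10Z)-9-acetoxy-4-[(tert-butyldimethylsilyl)oxy]-5-{[(2S,3R)-2,3-dimethyloxirane-2-carbonyl]oxy}-3-hydroxy-6,10-dimethyl-2-methylidene-12-[(triethylsilyl)oxy]dodeca-6,10-dienoate | CC[Si](CC)(CC)OC/C=C(/C)[C@@H](OC(C)=O)C/C=C(/C)[C@H](OC(=O)[C@@]1(C)O[C@@H]1C)[C@@H](O[Si](C)(C)C(C)(C)C)C(O)C(=C)C(=O)OC | intermediate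
25 | (Z)-allylic bromide: methyl (2Z,4S,5S,6Z,9S,10Z)-9-acetoxy-2-(bromomethyl)-4-[(tert-butyldimethylsilyl)oxy]-5-{[(2S,3R)-2,3-dimethyloxirane-2-carbonyl]oxy}-6,10-dimethyl-12-[(triethylsilyl)oxy]dodeca-2,6,10-trienoate | CC[Si](CC)(CC)OC/C=C(/C)[C@@H](OC(C)=O)C/C=C(/C)[C@H](OC(=O)[C@@]1(C)O[C@@H]1C)[C@@H](O[Si](C)(C)C(C)(C)C)/C=C(/C(=O)OC)CBr | intermediate
26 | open-chain bromo enal: methyl (2Z,4S,5S,6Z,9S,10Z)-9-acetoxy-2-(bromomethyl)-4-[(tert-butyldimethylsilyl)oxy]-5-{[(2S,3R)-2,3-dimethyloxirane-2-carbonyl]oxy}-6,10-dimethyl-12-oxododeca-2,6,10-trienoate | O=C/C=C(/C)[C@@H](OC(C)=O)C/C=C(/C)[C@H](OC(=O)[C@@]1(C)O[C@@H]1C)[C@@H](O[Si](C)(C)C(C)(C)C)/C=C(/C(=O)OC)CBr | intermediate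
27 | hydroxy ester: methyl (1(10)Z,3S,4Z,6S,7S,8S,9S)-3-acetoxy-8-[(tert-butyldimethylsilyl)oxy]-9-{[(2S,3R)-2,3-dimethyloxirane-2-carbonyl]oxy}-6-hydroxygermacra-1(10),4,11(13)-trien-12-oate | O[C@H]1/C=C(/C)[C@@H](OC(C)=O)C/C=C(/C)[C@H](OC(=O)[C@@]2(C)O[C@@H]2C)[C@@H](O[Si](C)(C)C(C)(C)C)[C@H]1C(=C)C(=O)OC | intermediate
28 | 8-O-silyl germacranolide: (1(10)Z,3S,4Z,6S,7S,8S,9S)-3-acetoxy-8-[(tert-butyldimethylsilyl)oxy]-9-{[(2S,3R)-2,3-dimethyloxirane-2-carbonyl]oxy}germacra-1(10),4,11(13)-trien-12,6-olide | C=C1C(=O)O[C@H]2/C=C(/C)[C@@H](OC(C)=O)C/C=C(/C)[C@H](OC(=O)[C@@]3(C)O[C@@H]3C)[C@@H](O[Si](C)(C)C(C)(C)C)[C@@H]12 | intermediate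
29 | CNP0137407.7: (1(10)Z,3S,4Z,6S,7R,8S,9S)-3-acetoxy-8-hydroxy-9-{[(2S,3R)-2,3-dimethyloxirane-2-carbonyl]oxy}germacra-1(10),4,11(13)-trien-12,6-olide | C=C1C(=O)O[C@H]2/C=C(/C)[C@@H](OC(C)=O)C/C=C(/C)[C@H](OC(=O)[C@@]3(C)O[C@@H]3C)[C@@H](O)[C@@H]12 | target

**Step count and risks**

Total step count: 19. Longest linear sequence: 15 steps (steps 5–19, from 8); steps 1–2 and 3–4 are two-step side branches.

The three steps most likely to fail:

Step 18 (macrocyclisation and lactonisation). The risks are oligomerisation and the wrong face at C7, or a 6,7-anti adduct. The fallback sets out from 25 and comes back at 28. Borylation of 25 with B2pin2 and catalytic Pd2(dba)3 in toluene gives the allylboronate methyl (2E,4S,5S,6Z,9S,10Z)-9-acetoxy-4-[(tert-butyldimethylsilyl)oxy]-5-{[(2S,3R)-2,3-dimethyloxirane-2-carbonyl]oxy}-6,10-dimethyl-2-[(4,4,5,5-tetramethyl-1,3,2-dioxaborolan-2-yl)methyl]-12-[(triethylsilyl)oxy]dodeca-2,6,10-trienoate F1. The Swern conditions of step 17 then give the boronate aldehyde, the 12-oxo analogue of F1 without the triethylsilyl group, F2, which is isolable because an ester-substituted allylboronate does not add to an aldehyde without activation. Sc(OTf)3 (10 mol %) in toluene at 2 mM then triggers an intramolecular allylboration through a closed six-membered chair, and the borate lactonises onto the methyl ester to give 28. This replaces the open organochromium pathway by a tight boron-centred transition state, and a chiral phosphoric acid can be used in place of Sc(OTf)3 if the facial bias has to be overridden.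

Step 9 (regioselective silylation of C8–OH over C9–OH). The fallback sets out from 14 and comes back at 15. MnO2 in CH2Cl2 oxidises only the allylic C9–OH to give the hydroxy enone (2R,4Z)-6-(1,3-dioxolan-2-yl)-2-hydroxy-N,N,4-trimethyl-3-oxohex-4-enamide F3. The single remaining hydroxyl is silylated (tBuMe2SiCl, imidazole) to give (2R,4Z)-2-[(tert-butyldimethylsilyl)oxy]-6-(1,3-dioxolan-2-yl)-N,N,4-trimethyl-3-oxohex-4-enamide F4. A 1,2-reduction with NaBH4 and CeCl3 in MeOH at −78 °C under Felkin–Anh control (silyloxy group anti to the hydride) then gives the 8,9-syn alcohol 15.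

Step 12 (C3 configuration in the chromium-mediated coupling). The fallback sets out from 18 and 7 and comes back at 19. Ligand-free coupling with CrCl2 and catalytic NiCl2 gives 19 together with its C7 epimer (2R,3S,4Z,7R,8Z)-2-[(tert-butyldimethylsilyl)oxy]-1-(dimethylamino)-7-hydroxy-4,8-dimethyl-1-oxo-10-[(triethylsilyl)oxy]deca-4,8-dien-3-yl (2S,3R)-2,3-dimethyloxirane-2-carboxylate F5. Buffered Dess–Martin oxidation of the mixture gives the enone (2R,3S,4Z,8Z)-2-[(tert-butyldimethylsilyl)oxy]-1-(dimethylamino)-4,8-dimethyl-1,7-dioxo-10-[(triethylsilyl)oxy]deca-4,8-dien-3-yl (2S,3R)-2,3-dimethyloxirane-2-carboxylate F6. Reduction with (R)-2-methyl-CBS-oxazaborolidine and catecholborane at −78 °C, with the alkenyl group as the large substituent, returns the 7S alcohol 19.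

**Further compounds**

F1 | step 18 | methyl (2E,4S,5S,6Z,9S,10Z)-9-acetoxy-4-[(tert-butyldimethylsilyl)oxy]-5-{[(2S,3R)-2,3-dimethyloxirane-2-carbonyl]oxy}-6,10-dimethyl-2-[(4,4,5,5-tetramethyl-1,3,2-dioxaborolan-2-yl)methyl]-12-[(triethylsilyl)oxy]dodeca-2,6,10-trienoate | CC[Si](CC)(CC)OC/C=C(/C)[C@@H](OC(C)=O)C/C=C(/C)[C@H](OC(=O)[C@@]1(C)O[C@@H]1C)[C@@H](O[Si](C)(C)C(C)(C)C)/C=C(/C(=O)OC)CB2OC(C)(C)C(C)(C)O2
F2 | step 18 | methyl (2E,4S,5S,6Z,9S,10Z)-9-acetoxy-4-[(tert-butyldimethylsilyl)oxy]-5-{[(2S,3R)-2,3-dimethyloxirane-2-carbonyl]oxy}-6,10-dimethyl-12-oxo-2-[(4,4,5,5-tetramethyl-1,3,2-dioxaborolan-2-yl)methyl]dodeca-2,6,10-trienoate | O=C/C=C(/C)[C@@H](OC(C)=O)C/C=C(/C)[C@H](OC(=O)[C@@]1(C)O[C@@H]1C)[C@@H](O[Si](C)(C)C(C)(C)C)/C=C(/C(=O)OC)CB2OC(C)(C)C(C)(C)O2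
F3 | step 9 | (2R,4Z)-6-(1,3-dioxolan-2-yl)-2-hydroxy-N,N,4-trimethyl-3-oxohex-4-enamide | C1COC(O1)C/C=C(/C)C(=O)[C@@H](O)C(=O)N(C)C
F4 | step 9 | (2R,4Z)-2-[(tert-butyldimethylsilyl)oxy]-6-(1,3-dioxolan-2-yl)-N,N,4-trimethyl-3-oxohex-4-enamide | C1COC(O1)C/C=C(/C)C(=O)[C@@H](O[Si](C)(C)C(C)(C)C)C(=O)N(C)C
F5 | step 12 | (2R,3S,4Z,7R,8Z)-2-[(tert-butyldimethylsilyl)oxy]-1-(dimethylamino)-7-hydroxy-4,8-dimethyl-1-oxo-10-[(triethylsilyl)oxy]deca-4,8-dien-3-yl (2S,3R)-2,3-dimethyloxirane-2-carboxylate | CC[Si](CC)(CC)OC/C=C(/C)[C@H](O)C/C=C(/C)[C@H](OC(=O)[C@@]1(C)O[C@@H]1C)[C@@H](O[Si](C)(C)C(C)(C)C)C(=O)N(C)C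
F6 | step 12 | (2R,3S,4Z,8Z)-2-[(tert-butyldimethylsilyl)oxy]-1-(dimethylamino)-4,8-dimethyl-1,7-dioxo-10-[(triethylsilyl)oxy]deca-4,8-dien-3-yl (2S,3R)-2,3-dimethyloxirane-2-carboxylate | CC[Si](CC)(CC)OC/C=C(/C)C(=O)C/C=C(/C)[C@H](OC(=O)[C@@]1(C)O[C@@H]1C)[C@@H](O[Si](C)(C)C(C)(C)C)C(=O)N(C)C
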